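The plan reads ring B plus the isopropenyl carbon C11 as the bicyclo[3.1.1]heptane of (+)-nopinone. C11 on C7 sits three bonds from C9 (C11–C7–C8–C9), so a retrosynthetic C9–C11 bond restores the pinane cyclobutane, with the C5 methyl syn to it. The precursor is a nopinone 1,5-diketone whose quaternary C5 carries that methyl and a C4-methyl-branched 3-oxobutyl chain. In one operation, HCl in acetic acid closes ring A (aldol cyclodehydration, C1–C10) and then cleaves the strained C9–C11 bond. This delivers the decalin enone with a C11 chloride as masked isopropenyl group. Dehydrogenation, dihydroxylation, hydrogenation, unmasking and two selective acylations complete the target.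

Key step: step 4

Remark (numbering and one assumption): eremophilane numbering is used (decalin C1–C10, C15 = methyl on C4, C14 = methyl on C5, C11–C13 = three-carbon unit on C7), and β is the face of the C5 methyl. The target then reads 4β,5β-dimethyl, 7β-isopropenyl, 10β-H, 8α-O-tigloyl, 9α-O-angeloyl (4S,5R,7R,8R,9S,10S). Commercial (+)-nopinone is assumed to be the (1R,5S) enantiomer in high enantiomeric purity, because its C5 becomes C7 of the target unchanged.

Step 1
Reactants: 1 (1R,5S)-(+)-nopinone
Product: 3 trans-3-methylnopinone (3S; methyl anti to the gem-dimethyl bridge), via nopinone lithium enolate 2 (not isolated)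
Conditions: LiN(i-Pr)2 (commercial solution), THF, −78 °C; MeI, −78 → 0 °C
Reagents that add atoms: iodomethane, CI
Why: Kinetic enolate alkylation: the bridgehead C1 cannot enolise, so only C3 (future C5) is deprotonated, and MeI should enter anti to the gem-dimethyl bridge, a centre that is planarised again in step 2 so that its configuration is of no consequence.

Step 2
Reactants: 3 trans-3-methylnopinone
Product: 5 trimethylsilyl enol ether of 3-methylnopinone (C2=C3 tetrasubstituted), via 3-methylnopinone lithium enolate 4 (not isolated)
Conditions: LiN(i-Pr)2 (commercial solution), THF, −78 → 0 °C; Me3SiCl, 0 °C → rt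
Reagents that add atoms: chlorotrimethylsilane, C[Si](C)(C)Cl
Why: O-silylation of a lithium enolate: 3 has a single enolisable hydrogen, so only one regioisomer can form, and a base route is preferred to Lewis-acidic silylating agents, which could attack the cyclobutane next to an activated carbonyl.

Step 3
Reactants: 5 trimethylsilyl enol ether of 3-methylnopinone; 6 (E)-pent-3-en-2-one
Product: 7 (3R)-3-methyl-3-[(2S)-4-oxopentan-2-yl]nopinone, the 1,5-diketone with C14 syn and the side chain anti to the gem-dimethyl bridge
Conditions: TiCl4 (1 equiv), CH2Cl2, −78 °C; then H2O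
Reagents that add atoms: none
Why: Mukaiyama–Michael addition forming C4–C5: the TiCl4-activated enone should be attacked from the methylene-bridge face, which fixes C5 with its methyl syn to C11, and the open transition state familiar from the same addition to 1-methyl-2-silyloxycyclohexenes is expected to place the C4 methyl cis to the C5 methyl, any C4 epimer being removed by chromatography at this stage.

Step 4
Reactants: 7 1,5-diketone
Product: 9 11-chloro-eremophil-1(10)-en-2-one (4β-Me 5β-Me 7β-chloroisopropyl), via tricyclic cyclobutane-bridged enone 8 (not isolated)
Conditions: HCl (g, saturated), AcOH, rt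
Reagents that add atoms: hydrogen chloride, Cl
Why: HCl enolises the methyl ketone of 7 toward C1, the enol adds to the protonated C10 carbonyl from the methylene-bridge face where the chain already sits, and loss of water gives enone 8. O-protonation of 8 then lets the C9–C11 σ-bond, which overlaps with the enone π-system, break to a linear dienol and a tertiary C11 cation; chloride traps the cation, the dienol ketonises by protonation at C9, and if the cyclobutane should open before the aldol event the same product 9 results. The closest known reaction type is the acid-induced Robinson-type cyclodehydration of nopinone-derived 1,5-diketones joined to the HCl opening of pinane-type cyclobutyl enones to chloroisopropyl cyclohexenones. Ring A closes in the favoured 6-(enolendo)-exo-trig aldol mode, and ring B is what remains of the bicycle once the four-membered ring is cut. No new stereocentre arises (C9 and C10 lose theirs), C4 and C5 are not enolisable, and C7 is retained as long as chloride capture in the HCl-saturated medium outruns hydride shift or elimination toward C7, which is why the run is kept at room temperature and stopped at full conversion. The selectivity required, cleavage of C9–C11 and not C9–C8 together with a single aldol mode, is secured by the tertiary versus primary cation and by C10 being flanked by quaternary C5 and bridgehead C9, so that only C1 can close a six-membered ring.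

Step 5
Reactants: 9 11-chloro-eremophil-1(10)-en-2-one
Product: 10 11-chloro-eremophila-1(10),8-dien-2-one
Conditions: DDQ (1.1 equiv), HCl (g)-saturated 1,4-dioxane, rt
Reagents that add atoms: none
Why: Acid-catalysed quinone dehydrogenation of an octalone to its linear dienone: HCl equilibrates 9 with the extended C2(OH)=C1–C10=C9 dienol, DDQ abstracts hydride from C8, and the HCl medium that created the C11 chloride preserves it, while no base is present that could remove the now vinylogously acidic C7–H.

Step 6
Reactants: 10 11-chloro-eremophila-1(10),8-dien-2-one
Product: 11 11-chloro-8α,9α-dihydroxy-eremophil-1(10)-en-2-one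
Conditions: OsO4 (5 mol %), NMO (1.2 equiv), acetone–H2O 9:1, 0 °C → rt
Reagents that add atoms: osmium tetroxide, O=[Os](=O)(=O)=O; N-methylmorpholine N-oxide, C[N+]1([O-])CCOCC1; water, O
Why: Catalytic OsO4/NMO syn-dihydroxylation: the disubstituted γ,δ-bond C8=C9 is more electron-rich than the α,β-bond C1=C10, the reagent should add from the α face, anti to both the C5 methyl and the C7 chloroisopropyl group, which sets C8 and C9 together, and the low water content spares the tertiary chloride.

Step 7
Reactants: 11 chloro enone diol
Product: 12 8α,9α-O-isopropylidene derivative of 11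
Conditions: Me2C(OMe)2, PPTS (cat.), CH2Cl2, rt
Reagents that add atoms: 2,2-dimethoxypropane, COC(C)(C)OC
Why: Acid-catalysed transketalisation of a cis-1,2-diol to a dioxolane, which touches no stereocentre, blocks isomerisation of the γ-hydroxy enone and puts bulk on the α face for the next step.

Step 8
Reactants: 12 enone acetonide
Product: 13 11-chloro-8α,9α-isopropylidenedioxy-10βH-eremophilan-2-one (cis-decalone)
Conditions: H2 (1 atm), Pd/C (palladium on carbon, 10 wt %), EtOAc, rt
Reagents that add atoms: none
Why: Heterogeneous catalytic hydrogenation of an octalone: adsorption cis to the angular methyl, the usual course for 4a-methyl octalones, is reinforced here by the α-face dioxolane whose C8 oxygen is 1,3-related to C10, so hydrogen should reach C10 from the β face and give the cis ring fusion, while the unactivated tertiary chloride, the acetal and the ketone are inert under neutral conditions.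

Step 9
Reactants: 13 cis-fused chloro decalone acetonide
Product: 14 8α,9α-isopropylidenedioxy-10βH-eremophil-11-en-2-one
Conditions: Al2O3 (neutral, activated), hexane–Et2O, rt → 35 °C
Reagents that add atoms: none
Why: Alumina-promoted dehydrochlorination of a chloroisopropyl group: loss of one of six exposed methyl hydrogens is favoured over the single hindered C7–H next to C8–O, so the isopropenyl rather than the isopropylidene isomer should prevail, with C7 untouched and no strong base near the ketone.

Step 10
Reactants: 14 isopropenyl acetonide
Product: 15 8α,9α-dihydroxy-10βH-eremophil-11-en-2-one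
Conditions: AcOH–H2O 4:1, 45 °C
Reagents that add atoms: none
Why: Mild aqueous acetal hydrolysis: acetic acid is strong enough to open the dioxolane but too weak to protonate the 1,1-disubstituted alkene, and no stereocentre is α to the ketone.

Step 11
Reactants: 15 cis-fused diol; 16 tiglic acid
Product: 18 9α-hydroxy-8α-tigloyloxy-10βH-eremophil-11-en-2-one, via tigloyl chloride 17 (not isolated)
Conditions: 16, (COCl)2, DMF (cat.), CH2Cl2, 0 °C → rt, evaporate; then 15, pyridine, CH2Cl2, −20 → 0 °C
Reagents that add atoms: none
Why: Acyl chloride esterification under kinetic control: in the preferred chair–chair form (C5 methyl and C7 isopropenyl equatorial on ring B) the C8 hydroxyl is equatorial whereas the C9 hydroxyl is axial and syn-axial to the C4–C5 bond, so one equivalent of 17 at low temperature should acylate O8 only, and pyridine is too weak a base to deconjugate the acyl chloride.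

Step 12
Reactants: 18 C8 mono-tiglate; 19 angelic acid
Product: 21 target CNP0249036.3, via angelic 2,4,6-trichlorobenzoic anhydride 20 (not isolated)
Conditions: 19, 2,4,6-Cl3C6H2COCl, Et3N (equimolar), toluene, rt; then 18, 75 °C
Reagents that add atoms: none
Why: Yamaguchi mixed-anhydride esterification run without a nucleophilic pyridine catalyst: omitting it avoids the addition–elimination path that turns angeloyl into tigloyl units, the hindered aroyl carbonyl directs the axial C9 hydroxyl to the angeloyl carbonyl, and the absence of excess amine limits migration of the C8 tiglate.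

Compound list
1 | (1R,5S)-(+)-nopinone (6,6-dimethylbicyclo[3.1.1]heptan-2-one) | CC1(C)[C@H]2CCC(=O)[C@@H]1C2 | starting material
2 | lithium C2=C3 enolate of nopinone (formed in the flask) | [Li+].CC1(C)[C@H]2CC=C([O-])[C@@H]1C2 | intermediate
3 | trans-3-methylnopinone, (3S), methyl anti to the gem-dimethyl bridge | CC1(C)[C@H]2C[C@H](C)C(=O)[C@@H]1C2 | intermediate
4 | lithium enolate of 3-methylnopinone (formed in the flask) | [Li+].CC1(C)[C@H]2CC(C)=C([O-])[C@@H]1C2 | intermediate
5 | 3,6,6-trimethyl-2-(trimethylsilyloxy)bicyclo[3.1.1]hept-2-ene, bridgeheads as in 1 | CC1(C)[C@H]2CC(C)=C(O[Si](C)(C)C)[C@@H]1C2 | intermediate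
6 | (E)-pent-3-en-2-one | C/C=C/C(C)=O | starting material
7 | (3R)-3-methyl-3-[(2S)-4-oxopentan-2-yl]nopinone (C14 syn, chain anti to the gem-dimethyl bridge) | CC1(C)[C@H]2C[C@](C)([C@@H](C)CC(C)=O)C(=O)[C@@H]1C2 | intermediate
8 | 4β,5β-dimethyl-9,11-cycloeremophil-1(10)-en-2-one, C11 bridging C7 and C9 on the β face (formed in the flask) | CC1(C)[C@H]2C[C@@]3(C)C(=CC(=O)C[C@@H]3C)[C@@H]1C2 | intermediate
9 | 11-chloro-eremophil-1(10)-en-2-one, 4β,5β-dimethyl, 7β-(2-chloropropan-2-yl) | CC(C)(Cl)[C@H]1C[C@@]2(C)C(=CC(=O)C[C@@H]2C)CC1 | intermediate
10 | 11-chloro-eremophila-1(10),8-dien-2-one, stereocentres as in 9 | CC(C)(Cl)[C@H]1C[C@@]2(C)C(=CC(=O)C[C@@H]2C)C=C1 | intermediate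
11 | 11-chloro-8α,9α-dihydroxy-eremophil-1(10)-en-2-one | CC(C)(Cl)[C@H]1C[C@@]2(C)C(=CC(=O)C[C@@H]2C)[C@H](O)[C@@H]1O | intermediate
12 | 11-chloro-8α,9α-isopropylidenedioxy-eremophil-1(10)-en-2-one | CC(C)(Cl)[C@H]1C[C@@]2(C)C(=CC(=O)C[C@@H]2C)[C@@H]3OC(C)(C)O[C@H]13 | intermediate
13 | 11-chloro-8α,9α-isopropylidenedioxy-10βH-eremophilan-2-one (cis-decalone) | CC(C)(Cl)[C@H]1C[C@@]2(C)[C@H](CC(=O)C[C@@H]2C)[C@@H]3OC(C)(C)O[C@H]13 | intermediate
14 | 8α,9α-isopropylidenedioxy-10βH-eremophil-11-en-2-one | C=C(C)[C@H]1C[C@@]2(C)[C@H](CC(=O)C[C@@H]2C)[C@@H]3OC(C)(C)O[C@H]13 | intermediate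
15 | 8α,9α-dihydroxy-10βH-eremophil-11-en-2-one | C=C(C)[C@H]1C[C@@]2(C)[C@H](CC(=O)C[C@@H]2C)[C@H](O)[C@@H]1O | intermediate
16 | tiglic acid, (E)-2-methylbut-2-enoic acid | OC(=O)/C(C)=C/C | starting material
17 | tigloyl chloride (formed in the flask) | ClC(=O)/C(C)=C/C | intermediate
18 | 9α-hydroxy-8α-tigloyloxy-10βH-eremophil-11-en-2-one | C=C(C)[C@H]1C[C@@]2(C)[C@H](CC(=O)C[C@@H]2C)[C@H](O)[C@@H]1OC(=O)/C(C)=C/C | intermediate
19 | angelic acid, (Z)-2-methylbut-2-enoic acid | OC(=O)/C(C)=C\C | starting material
20 | angelic 2,4,6-trichlorobenzoic anhydride (formed in the flask) | O=C(OC(=O)/C(C)=C\C)c1c(Cl)cc(Cl)cc1Cl | intermediate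
21 | 9α-angeloyloxy-8α-tigloyloxy-10βH-eremophil-11-en-2-one, (4S,5R,7R,8R,9S,10S), CNP0249036.3 | C=C(C)[C@H]1C[C@@]2(C)[C@H](CC(=O)C[C@@H]2C)[C@H](OC(=O)/C(C)=C\C)[C@@H]1OC(=O)/C(C)=C/C | target

Total step count: 12. Longest linear sequence: 12 steps (1 → 21); 6, 16 and 19 are bought and enter directly.

Steps most likely to fail

Step 3. The open transition state may discriminate poorly between the two faces of the enone β-carbon (C4). Bond formation at the fully substituted enol carbon may also be slow enough for desilylation to compete. The fallback gives up the silyl enol ether and runs a classical Robinson annulation in an aprotic, cation-bridged medium. Ketone 3 is deprotonated with NaH in dioxane and 6 is added slowly. The crude Michael and ketol mixture is then dehydrated with KOH in EtOH. C4 is thus set in a closed, metal-chelated transition state, a different control element. The fallback sets out from 3 (with 6) and rejoins the route at 8, which is isolated in this case and freed of any C4 epimer. Treatment with HCl in AcOH, as in the second half of step 4, then carries 8 to 9.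

Step 12. Acylation of the axial, 1,3-diaxially crowded C9 hydroxyl may be slow. That would give time for Z-to-E isomerisation of the activated angeloyl unit and for migration of the tigloyl group from O8 to O9. The fallback builds the Z-alkene on the ester instead of importing it with the acid. Starting from 18, the C9 hydroxyl is esterified with the small 2-[bis(2,2,2-trifluoroethoxy)phosphoryl]propanoic acid (EDC, DMAP, CH2Cl2, rt). DMAP is harmless here because no Z-alkene is present yet. This gives the C9 phosphonopropionate F2 as an inconsequential mixture at the phosphonate carbon. A Still–Gennari olefination (KN(SiMe3)2, 18-crown-6, THF, −78 °C, then acetaldehyde) then forms the Z-trisubstituted enoate and returns to the route at 21.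

Step 5. Once C7–H becomes part of the extended enone system, loss of HCl across C7–C11 may set in. Hydride abstraction could also stray to C3–C4 or continue past the dienone. The fallback replaces quinone hydride abstraction with palladium-mediated β-hydride elimination on a preformed dienol ether. Starting from 9, t-BuMe2SiOTf and Et3N in CH2Cl2 at 0 °C give the thermodynamic linear dienol silyl ether F1; the amine meets only substrates whose C7–H is not yet activated. A Saegusa–Ito oxidation of F1 with Pd(OAc)2 (divalent palladium) in MeCN at rt then installs C8=C9 and comes back to the route at 10.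

Further compounds
F0 | step 3 | none | none
F1 | step 5 | 2-(tert-butyldimethylsilyloxy)-11-chloro-eremophila-1,9-diene (linear dienol silyl ether, C1=C2 and C9=C10) | CC(C)(Cl)[C@H]1C[C@@]2(C)C(=CC1)C=C(O[Si](C)(C)C(C)(C)C)C[C@@H]2C
F2 | step 12 | 9α-{2-[bis(2,2,2-trifluoroethoxy)phosphoryl]propanoyloxy}-8α-tigloyloxy-10βH-eremophil-11-en-2-one | C=C(C)[C@H]1C[C@@]2(C)[C@H](CC(=O)C[C@@H]2C)[C@H](OC(=O)C(C)P(=O)(OCC(F)(F)F)OCC(F)(F)F)[C@@H]1OC(=O)/C(C)=C/C
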